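The flavanone hetero ring is cut first, at C4''–C4a'' (Friedel–Crafts acylation) and at O1''–C2'' (Mitsunobu etherification). The 3-(2,4,6-trihydroxyphenyl)flavone that remains is then cut at C4–C4a and O1–C2 (flavone atoms unprimed, flavanone atoms double-primed).
Enabling feature: flavone ring A carries O1, O5 and O7 on alternate carbons, so apart from the O7 methyl group it is phloroglucinol. C2, C3 and C4, with the anisyl group on C2 and the aryl group on C3, are the backbone of a single alpha-aryl aroylacetate, and acylation at any carbon of the C3-symmetric phenol gives the same flavone.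
Forward order: phloroglucinol serves twice. As its tribenzyl ether it is built into the ketoester (glyoxylate hydroxyalkylation, ionic reduction, enolate aroylation), and as the free phenol it supplies ring A in the thermal fusion that closes flavone ring C.
O7 methylation and hydrogenolysis then expose the second phloroglucinol ring. Its para oxygen becomes O1'' and either of its two equivalent CH carbons becomes C4a''; the flavanone hetero ring closes last.
Stereochemistry: C2'' (R) is the only stereocentre. It comes from an (S)-beta-hydroxy ester made by asymmetric transfer hydrogenation and is inverted in the Mitsunobu step; an electron-poor benzyl carbonate on the 4-hydroxyphenyl ring guards it against ionisation until a neutral final hydrogenolysis.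
Key step: step 5

Assumption: the C3–C6'' biaryl axis has no descriptor in the target and is flanked by two hydroxyl groups, so it is treated as configurationally labile and only C2'' is controlled.

Step 1
Reactants: 1 phloroglucinol
Product: 2 1,3,5-tris(benzyloxy)benzene
Conditions: BnBr (3.3 equiv), K2CO3 (4 equiv), DMF, 60 °C
Reagents that add atoms: benzyl bromide, BrCc1ccccc1
Why: Williamson etherification, in which carbonate in a dipolar aprotic solvent should keep the phloroglucinol anions reacting mainly at oxygen, and C-benzylated side products should be removable by crystallisation.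

Step 2
Reactants: 2 1,3,5-tris(benzyloxy)benzene; 3 ethyl glyoxylate
Product: 4 ethyl 2-hydroxy-2-[2,4,6-tris(benzyloxy)phenyl]acetate (racemic)
Conditions: 3 (2 equiv, freshly depolymerised), Yb(OTf)3 (10 mol %), CH2Cl2, 0 °C to rt
Reagents that add atoms: none
Why: Lewis acid catalysed Friedel–Crafts hydroxyalkylation, in which the trialkoxyarene adds to the activated aldehyde at any of its three equivalent carbons, excess aldehyde at low temperature should hold back a second arylation, and the racemic centre is erased in step 3.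

Step 3
Reactants: 4 ethyl 2-hydroxy-2-[2,4,6-tris(benzyloxy)phenyl]acetate
Product: 5 ethyl 2-[2,4,6-tris(benzyloxy)phenyl]acetate
Conditions: Et3SiH (2.5 equiv), TFA (5 equiv), CH2Cl2, 0 °C
Reagents that add atoms: none
Why: Ionic hydrogenation of Kursanov–Parnes type, in which TFA ionises the benzylic alcohol to a cation stabilised by three alkoxy donors despite the ester, and the silane should deliver hydride before the benzyl ethers are attacked at 0 °C.

Step 4
Reactants: 5 ethyl 2-[2,4,6-tris(benzyloxy)phenyl]acetate; 6 4-methoxybenzoyl chloride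
Product: 7 ethyl 3-(4-methoxyphenyl)-3-oxo-2-[2,4,6-tris(benzyloxy)phenyl]propanoate (racemic, enolisable)
Conditions: LiHMDS (2.2 equiv), THF, −78 °C; then 6 (1.1 equiv), −78 to −20 °C; aq NH4Cl
Reagents that add atoms: none
Why: Crossed Claisen-type C-acylation of a lithium ester enolate with an acid chloride, in which the second equivalent of base removes the acidic proton of the product so that conversion can be complete, and the new centre is enolisable and of no consequence.

Step 5
Reactants: 7 ethyl 3-(4-methoxyphenyl)-3-oxo-2-[2,4,6-tris(benzyloxy)phenyl]propanoate; 1 phloroglucinol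
Product: 10 5,7-dihydroxy-2-(4-methoxyphenyl)-3-[2,4,6-tris(benzyloxy)phenyl]chromen-4-one, via aroyl(aryl)ketene 8 (not isolated), via C-acylphloroglucinol diketone 9 (not isolated)
Conditions: 1 (3 equiv), neat melt under Ar, 240 °C (microwave), open vessel, 10–20 min
Reagents that add atoms: none
Why: Mentzer chromone synthesis, a formal [3+3] annulation: above roughly 200 °C the enol of 7 expels ethanol to give alpha-oxoketene 8, whose sp carbon stays accessible although the neighbouring aryl group carries two ortho benzyloxy groups. A ring carbon of molten phloroglucinol adds to that carbon (bond C4–C4a) and rearomatisation gives diketone 9. One of the two phenols flanking the new acyl group then attacks the anisoyl carbonyl in a 6-exo-trig closure (bond O1–C2), and loss of water aromatises the pyranone and makes the sequence irreversible. The closest known reactions are the thermal and microwave fusions of phloroglucinol with aroylacetates to flavones and of phenols with alpha-aryl acetoacetates to 2-methylisoflavones; no stereocentre is formed. Chromone must win over coumarin, which the absence of acid and the hindered, diaryl-flanked ketone (a poor acceptor for Pechmann-type arene attack) should secure, and one annulation must win over two, which the excess of 1 and the chelated, acyl-deactivated ring A of 10 should secure. Site selectivity needs no control because the three carbons and three hydroxyl groups of 1 are equivalent, and aryl benzyl ethers are known to withstand short heating at this temperature.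

Step 6
Reactants: 10 5,7-dihydroxy-2-(4-methoxyphenyl)-3-[2,4,6-tris(benzyloxy)phenyl]chromen-4-one
Product: 11 5-hydroxy-7-methoxy-2-(4-methoxyphenyl)-3-[2,4,6-tris(benzyloxy)phenyl]chromen-4-one
Conditions: MeI (1.1 equiv), K2CO3 (1.2 equiv), acetone, reflux
Reagents that add atoms: iodomethane, CI
Why: Chemoselective Williamson methylation, in which the 7-OH is the most acidic phenol (a vinylogous acid) while the 5-OH is locked in a hydrogen bond to the C4 carbonyl, so one equivalent of electrophile should react at O7 only.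

Step 7
Reactants: 11 5-hydroxy-7-methoxy-2-(4-methoxyphenyl)-3-[2,4,6-tris(benzyloxy)phenyl]chromen-4-one
Product: 12 5-hydroxy-7-methoxy-2-(4-methoxyphenyl)-3-(2,4,6-trihydroxyphenyl)chromen-4-one
Conditions: H2 (1 atm), 10% Pd/C, THF/MeOH, rt
Reagents that add atoms: none
Why: Catalytic hydrogenolysis of aryl benzyl ethers, under which the tetrasubstituted C2=C3 bond of the vinylogous ester and the methyl ethers should be inert at one atmosphere of hydrogen.

Step 8
Reactants: 13 methyl 4-hydroxybenzoate; 14 tert-butyl acetate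
Product: 15 tert-butyl 3-(4-hydroxyphenyl)-3-oxopropanoate
Conditions: LDA (4.5 equiv), 14 (4.2 equiv), THF, −78 °C; then 13, −78 °C to rt; aq NH4Cl
Reagents that add atoms: none
Why: Crossed Claisen condensation with the lithium enolate of tert-butyl acetate, in which one equivalent is spent on the phenol, the excess attacks the methyl ester, and the product rests as its enolate until work-up.

Step 9
Reactants: 15 tert-butyl 3-(4-hydroxyphenyl)-3-oxopropanoate
Product: 16 tert-butyl 3-{4-[(benzyloxy)carbonyloxy]phenyl}-3-oxopropanoate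
Conditions: CbzCl (1.05 equiv), Et3N (1.1 equiv), CH2Cl2, 0 °C
Reagents that add atoms: benzyl chloroformate, O=C(Cl)OCc1ccccc1
Why: Chemoselective O-acylation to an aryl carbonate, in which the para-acylphenol is more acidic and more exposed than the ketoester enol and should be captured first, giving a group that makes the ring electron-poor yet leaves by neutral hydrogenolysis.

Step 10
Reactants: 16 tert-butyl 3-{4-[(benzyloxy)carbonyloxy]phenyl}-3-oxopropanoate
Product: 17 tert-butyl (3S)-3-{4-[(benzyloxy)carbonyloxy]phenyl}-3-hydroxypropanoate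
Conditions: RuCl(p-cymene)[(S,S)-TsDPEN] (1 mol %), HCO2H/Et3N (5:2), EtOAc, 30 °C
Reagents that add atoms: none
Why: Noyori asymmetric transfer hydrogenation, in which the CH/pi contact between the cymene ligand and the aryl group of the ketone fixes the exposed face, so the (S,S)-ligand should give the (S)-carbinol as it does with aryl alkyl ketones, and the acidic medium leaves carbonate and tert-butyl ester intact.

Step 11
Reactants: 12 5-hydroxy-7-methoxy-2-(4-methoxyphenyl)-3-(2,4,6-trihydroxyphenyl)chromen-4-one; 17 tert-butyl (3S)-3-{4-[(benzyloxy)carbonyloxy]phenyl}-3-hydroxypropanoate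
Product: 18 tert-butyl (3R)-3-{4-[(benzyloxy)carbonyloxy]phenyl}-3-{3,5-dihydroxy-4-[5-hydroxy-7-methoxy-2-(4-methoxyphenyl)-4-oxochromen-3-yl]phenoxy}propanoate
Conditions: 17 (1.05 equiv), PPh3 (1.3 equiv), DIAD (1.3 equiv, slow addition), THF/toluene, −10 °C to rt
Reagents that add atoms: none
Why: Mitsunobu etherification with SN2 inversion of the (S)-carbinol to the (R)-aryl ether, in which the para phenol is the only one neither chelated (5-OH) nor pressed against the perpendicular flavone (the two ortho phenols), the bulky secondary electrophile should amplify that difference, and the electron-poor aryl ring disfavours the ionisation that would erode the configuration.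

Step 12
Reactants: 18 tert-butyl (3R)-3-{4-[(benzyloxy)carbonyloxy]phenyl}-3-{3,5-dihydroxy-4-[5-hydroxy-7-methoxy-2-(4-methoxyphenyl)-4-oxochromen-3-yl]phenoxy}propanoate
Product: 20 benzyl 4-{(2R)-5,7-dihydroxy-6-[5-hydroxy-7-methoxy-2-(4-methoxyphenyl)-4-oxochromen-3-yl]-4-oxochroman-2-yl}phenyl carbonate, via free carboxylic acid 19 (not isolated)
Conditions: TFA/CH2Cl2 (1:3), Et3SiH (3 equiv), 0 °C to rt; evaporate with toluene; TFAA (4 equiv), CH2Cl2, 0 °C to rt; MeOH quench
Reagents that add atoms: none
Why: Acidolysis of the tert-butyl ester followed by TFAA-promoted intramolecular Friedel–Crafts acylation, in which the two carbons ortho to the ether oxygen are equivalent so only one chromanone can form, the phloroglucinol ring should react at or below room temperature, the silane intercepts the tert-butyl cation, and the stereocentre is untouched and shielded from heterolysis by the carbonate-deactivated aryl group.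

Step 13
Reactants: 20 benzyl 4-{(2R)-5,7-dihydroxy-6-[5-hydroxy-7-methoxy-2-(4-methoxyphenyl)-4-oxochromen-3-yl]-4-oxochroman-2-yl}phenyl carbonate
Product: 21 (2R)-5,7-dihydroxy-6-[5-hydroxy-7-methoxy-2-(4-methoxyphenyl)-4-oxochromen-3-yl]-2-(4-hydroxyphenyl)chroman-4-one (CNP0292254.1)
Conditions: H2 (1 atm), 10% Pd/C, EtOAc, rt; filtration, no base in work-up
Reagents that add atoms: none
Why: Hydrogenolysis of a benzyl carbonate with loss of carbon dioxide, a neutral unmasking that avoids the base-induced opening to the chalcone by which 4'-hydroxyflavanones racemise, and in which the primary benzyl C–O bond should cleave much faster than the cyclic C2''–O1'' bond.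

Compound list
1 | phloroglucinol | Oc1cc(O)cc(O)c1 | starting material
2 | 1,3,5-tris(benzyloxy)benzene | c1ccc(COc2cc(OCc3ccccc3)cc(OCc3ccccc3)c2)cc1 | intermediate
3 | ethyl glyoxylate | CCOC(=O)C=O | starting material
4 | ethyl 2-hydroxy-2-[2,4,6-tris(benzyloxy)phenyl]acetate (racemic) | CCOC(=O)C(O)c1c(OCc2ccccc2)cc(OCc2ccccc2)cc1OCc1ccccc1 | intermediate
5 | ethyl 2-[2,4,6-tris(benzyloxy)phenyl]acetate | CCOC(=O)Cc1c(OCc2ccccc2)cc(OCc2ccccc2)cc1OCc1ccccc1 | intermediate
6 | 4-methoxybenzoyl chloride | COc1ccc(C(=O)Cl)cc1 | starting material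
7 | ethyl 3-(4-methoxyphenyl)-3-oxo-2-[2,4,6-tris(benzyloxy)phenyl]propanoate (racemic, enolisable) | CCOC(=O)C(C(=O)c1ccc(OC)cc1)c1c(OCc2ccccc2)cc(OCc2ccccc2)cc1OCc1ccccc1 | intermediate
8 | (4-methoxybenzoyl)[2,4,6-tris(benzyloxy)phenyl]ketene (not isolated) | O=C=C(C(=O)c1ccc(OC)cc1)c1c(OCc2ccccc2)cc(OCc2ccccc2)cc1OCc1ccccc1 | intermediate
9 | 1-(4-methoxyphenyl)-3-(2,4,6-trihydroxyphenyl)-2-[2,4,6-tris(benzyloxy)phenyl]propane-1,3-dione (racemic, not isolated) | COc1ccc(cc1)C(=O)C(C(=O)c1c(O)cc(O)cc1O)c1c(OCc2ccccc2)cc(OCc2ccccc2)cc1OCc1ccccc1 | intermediate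
10 | 5,7-dihydroxy-2-(4-methoxyphenyl)-3-[2,4,6-tris(benzyloxy)phenyl]chromen-4-one | COc1ccc(-c2oc3cc(O)cc(O)c3c(=O)c2-c2c(OCc3ccccc3)cc(OCc3ccccc3)cc2OCc2ccccc2)cc1 | intermediate
11 | 5-hydroxy-7-methoxy-2-(4-methoxyphenyl)-3-[2,4,6-tris(benzyloxy)phenyl]chromen-4-one | COc1ccc(-c2oc3cc(OC)cc(O)c3c(=O)c2-c2c(OCc3ccccc3)cc(OCc3ccccc3)cc2OCc2ccccc2)cc1 | intermediate
12 | 5-hydroxy-7-methoxy-2-(4-methoxyphenyl)-3-(2,4,6-trihydroxyphenyl)chromen-4-one | COc1ccc(-c2oc3cc(OC)cc(O)c3c(=O)c2-c2c(O)cc(O)cc2O)cc1 | intermediate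
13 | methyl 4-hydroxybenzoate | COC(=O)c1ccc(O)cc1 | starting material
14 | tert-butyl acetate | CC(=O)OC(C)(C)C | starting material
15 | tert-butyl 3-(4-hydroxyphenyl)-3-oxopropanoate | CC(C)(C)OC(=O)CC(=O)c1ccc(O)cc1 | intermediate
16 | tert-butyl 3-{4-[(benzyloxy)carbonyloxy]phenyl}-3-oxopropanoate | CC(C)(C)OC(=O)CC(=O)c1ccc(OC(=O)OCc2ccccc2)cc1 | intermediate
17 | tert-butyl (3S)-3-{4-[(benzyloxy)carbonyloxy]phenyl}-3-hydroxypropanoate | CC(C)(C)OC(=O)C[C@H](O)c1ccc(OC(=O)OCc2ccccc2)cc1 | intermediate
18 | tert-butyl (3R)-3-{4-[(benzyloxy)carbonyloxy]phenyl}-3-{3,5-dihydroxy-4-[5-hydroxy-7-methoxy-2-(4-methoxyphenyl)-4-oxochromen-3-yl]phenoxy}propanoate | COc1ccc(-c2oc3cc(OC)cc(O)c3c(=O)c2-c2c(O)cc(O[C@H](CC(=O)OC(C)(C)C)c3ccc(OC(=O)OCc4ccccc4)cc3)cc2O)cc1 | intermediate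
19 | (3R)-3-{4-[(benzyloxy)carbonyloxy]phenyl}-3-{3,5-dihydroxy-4-[5-hydroxy-7-methoxy-2-(4-methoxyphenyl)-4-oxochromen-3-yl]phenoxy}propanoic acid (not isolated) | COc1ccc(-c2oc3cc(OC)cc(O)c3c(=O)c2-c2c(O)cc(O[C@H](CC(=O)O)c3ccc(OC(=O)OCc4ccccc4)cc3)cc2O)cc1 | intermediate
20 | benzyl 4-{(2R)-5,7-dihydroxy-6-[5-hydroxy-7-methoxy-2-(4-methoxyphenyl)-4-oxochromen-3-yl]-4-oxochroman-2-yl}phenyl carbonate | COc1ccc(-c2oc3cc(OC)cc(O)c3c(=O)c2-c2c(O)cc3c(c2O)C(=O)C[C@H](c2ccc(OC(=O)OCc4ccccc4)cc2)O3)cc1 | intermediate
21 | (2R)-5,7-dihydroxy-6-[5-hydroxy-7-methoxy-2-(4-methoxyphenyl)-4-oxochromen-3-yl]-2-(4-hydroxyphenyl)chroman-4-one (CNP0292254.1) | COc1ccc(-c2oc3cc(OC)cc(O)c3c(=O)c2-c2c(O)cc3c(c2O)C(=O)C[C@H](c2ccc(O)cc2)O3)cc1 | target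

Total step count: 13.
Longest linear sequence: 10 steps (steps 1 to 7, then 11 to 13). The side chain takes 3 steps (8 to 10).

Steps most likely to fail

**Step 5.**
- Risk: the two ortho benzyloxy groups may slow capture of the ketene by the arene. Dealkoxycarbonylation by the released water, thermal benzyl transfer to phloroglucinol, or Pechmann-type closure could then take over.
- Fallback, from 2 back to 10: the pyranone is assembled stepwise by the deoxybenzoin route, which makes C4–C4a at 0 °C and C2–C3 by an intramolecular acyl shift. Vilsmeier–Haack formylation of 2 (POCl3, DMF) should give 2,4,6-tris(benzyloxy)benzaldehyde F1. Van Leusen reductive cyanation (TosMIC, t-BuOK, DME, then MeOH) should convert it into [2,4,6-tris(benzyloxy)phenyl]acetonitrile F2. Houben–Hoesch acylation of 1 with this nitrile (ZnCl2, HCl gas, Et2O, 0 °C, then warm water) should give 1-(2,4,6-trihydroxyphenyl)-2-[2,4,6-tris(benzyloxy)phenyl]ethanone F3. Exhaustive aroylation with 6 (K2CO3, acetone, reflux) should set off a Baker–Venkataraman shift and cyclodehydration of Kostanecki–Robinson type, giving 5,7-bis(4-methoxybenzoyloxy)-2-(4-methoxyphenyl)-3-[2,4,6-tris(benzyloxy)phenyl]chromen-4-one F4. Methanolysis of its two aryl esters (K2CO3, MeOH, rt) gives 10.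

**Step 11.**
- Risk: alkylation may spread from the para phenol to the two hindered phenols, and the activated beta-hydroxy ester may undergo beta-elimination while substitution is slow.
- Fallback, from 12 back to 19: the para oxygen is singled out with protecting groups instead of in the coupling itself. A very bulky silyl chloride (TIPSCl, imidazole, DMF, 0 °C) should select the exposed phenol more sharply and give 3-[2,6-dihydroxy-4-(triisopropylsilyloxy)phenyl]-5-hydroxy-7-methoxy-2-(4-methoxyphenyl)chromen-4-one F5; wrongly silylated material can be returned to 12 with fluoride. Boc2O with catalytic DMAP should cap the two ortho phenols to give the bis(tert-butyl carbonate) silyl ether F6. Buffered fluoride (TBAF, AcOH, THF, 0 °C) should free the para phenol to give the bis(tert-butyl carbonate) phenol F7. This phenol is now the only free unchelated one and is more acidic, which should favour substitution over elimination. Mitsunobu coupling with 17 under the conditions of step 11 should give the (3R)-ether bis(tert-butyl carbonate) F8. The TFA/Et3SiH stage of step 12 removes both carbonates together with the tert-butyl ester and delivers 19.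

**Step 12.**
- Risk: O-trifluoroacetylation of the two free ring phenols may switch off the arene, intermolecular ester formation may compete, and a longer time in acid would invite heterolysis of the benzylic C–O bond with loss of configuration.
- Fallback, from 18 back to 21: the closure is run on a trialkoxyarene, the substrate class for which it is best established. Neutral Mitsunobu benzylation of 18 (BnOH, PPh3, DIAD, THF) should give the 3,5-bis(benzyloxy) ether tert-butyl ester F9. TFA/Et3SiH should give the corresponding 3,5-bis(benzyloxy) ether acid F10, and TFAA in CH2Cl2 at 0 °C should close it to the (2R)-5,7-bis(benzyloxy)flavanone benzyl carbonate F11. A single hydrogenolysis (H2, 10% Pd/C, EtOAc) removes the two benzyl ethers and the benzyl carbonate to give 21.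

Further compounds
F1 | step 5 | 2,4,6-tris(benzyloxy)benzaldehyde | O=Cc1c(OCc2ccccc2)cc(OCc2ccccc2)cc1OCc1ccccc1
F2 | step 5 | [2,4,6-tris(benzyloxy)phenyl]acetonitrile | N#CCc1c(OCc2ccccc2)cc(OCc2ccccc2)cc1OCc1ccccc1
F3 | step 5 | 1-(2,4,6-trihydroxyphenyl)-2-[2,4,6-tris(benzyloxy)phenyl]ethanone | O=C(Cc1c(OCc2ccccc2)cc(OCc2ccccc2)cc1OCc1ccccc1)c1c(O)cc(O)cc1O
F4 | step 5 | 5,7-bis(4-methoxybenzoyloxy)-2-(4-methoxyphenyl)-3-[2,4,6-tris(benzyloxy)phenyl]chromen-4-one | COc1ccc(cc1)C(=O)Oc1cc(OC(=O)c2ccc(OC)cc2)c2c(c1)oc(-c1ccc(OC)cc1)c(-c1c(OCc3ccccc3)cc(OCc3ccccc3)cc1OCc1ccccc1)c2=O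
F5 | step 11 | 3-[2,6-dihydroxy-4-(triisopropylsilyloxy)phenyl]-5-hydroxy-7-methoxy-2-(4-methoxyphenyl)chromen-4-one | COc1ccc(-c2oc3cc(OC)cc(O)c3c(=O)c2-c2c(O)cc(O[Si](C(C)C)(C(C)C)C(C)C)cc2O)cc1
F6 | step 11 | bis(tert-butyl carbonate) silyl ether: 3-[2,6-bis(tert-butoxycarbonyloxy)-4-(triisopropylsilyloxy)phenyl]-5-hydroxy-7-methoxy-2-(4-methoxyphenyl)chromen-4-one | COc1ccc(-c2oc3cc(OC)cc(O)c3c(=O)c2-c2c(OC(=O)OC(C)(C)C)cc(O[Si](C(C)C)(C(C)C)C(C)C)cc2OC(=O)OC(C)(C)C)cc1
F7 | step 11 | bis(tert-butyl carbonate) phenol: 3-[2,6-bis(tert-butoxycarbonyloxy)-4-hydroxyphenyl]-5-hydroxy-7-methoxy-2-(4-methoxyphenyl)chromen-4-one | COc1ccc(-c2oc3cc(OC)cc(O)c3c(=O)c2-c2c(OC(=O)OC(C)(C)C)cc(O)cc2OC(=O)OC(C)(C)C)cc1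
F8 | step 11 | (3R)-ether bis(tert-butyl carbonate): tert-butyl (3R)-3-{4-[(benzyloxy)carbonyloxy]phenyl}-3-{3,5-bis(tert-butoxycarbonyloxy)-4-[5-hydroxy-7-methoxy-2-(4-methoxyphenyl)-4-oxochromen-3-yl]phenoxy}propanoate | COc1ccc(-c2oc3cc(OC)cc(O)c3c(=O)c2-c2c(OC(=O)OC(C)(C)C)cc(O[C@H](CC(=O)OC(C)(C)C)c3ccc(OC(=O)OCc4ccccc4)cc3)cc2OC(=O)OC(C)(C)C)cc1
F9 | step 12 | 3,5-bis(benzyloxy) ether tert-butyl ester: tert-butyl (3R)-3-{4-[(benzyloxy)carbonyloxy]phenyl}-3-{3,5-bis(benzyloxy)-4-[5-hydroxy-7-methoxy-2-(4-methoxyphenyl)-4-oxochromen-3-yl]phenoxy}propanoate | COc1ccc(-c2oc3cc(OC)cc(O)c3c(=O)c2-c2c(OCc3ccccc3)cc(O[C@H](CC(=O)OC(C)(C)C)c3ccc(OC(=O)OCc4ccccc4)cc3)cc2OCc2ccccc2)cc1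
F10 | step 12 | 3,5-bis(benzyloxy) ether acid: (3R)-3-{4-[(benzyloxy)carbonyloxy]phenyl}-3-{3,5-bis(benzyloxy)-4-[5-hydroxy-7-methoxy-2-(4-methoxyphenyl)-4-oxochromen-3-yl]phenoxy}propanoic acid | COc1ccc(-c2oc3cc(OC)cc(O)c3c(=O)c2-c2c(OCc3ccccc3)cc(O[C@H](CC(=O)O)c3ccc(OC(=O)OCc4ccccc4)cc3)cc2OCc2ccccc2)cc1
F11 | step 12 | (2R)-5,7-bis(benzyloxy)flavanone benzyl carbonate: benzyl 4-{(2R)-5,7-bis(benzyloxy)-6-[5-hydroxy-7-methoxy-2-(4-methoxyphenyl)-4-oxochromen-3-yl]-4-oxochroman-2-yl}phenyl carbonate | COc1ccc(-c2oc3cc(OC)cc(O)c3c(=O)c2-c2c(OCc3ccccc3)cc3c(c2OCc2ccccc2)C(=O)C[C@H](c2ccc(OC(=O)OCc4ccccc4)cc2)O3)cc1
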